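**Assumption:** commercial natural phytol (7R,11R; the E/Z ratio is irrelevant because the alkene is cleaved in step 1) and (S)-3-hydroxybutanoic acid are the chiral starting materials.

The route has not been run; steps 7, 9 and 10 are the least precedented and are flagged at the end.

## Retrosynthetic overview

1. Pyran ring last: the C8a–O1 bond is closed by reductive cyclisation of p-quinone 15 through its cyclic hemiketal, so the tertiary C2–O bond is never broken.
2. Benzenoid ring: Diels–Alder / ring-opening aromatisation of ynone 11 with 3-methyl-2-silyloxyfuran 13 gives the 2-acyl-3,6-dimethylhydroquinone 14.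
3. C2 quaternary carbinol: cuprate addition of the C16 unit 4 to Seebach dioxinone 8 (from (S)-3-hydroxybutanoic acid, self-regeneration of the stereocentre); propyne then converts dioxanone 9 into ynone 11.
4. C4′ and C8′: bought in natural phytol, degraded to C16 iodide 4 by ozonolysis, haloform cleavage and iododecarboxylation.
5. Ring order: arene (step 9), then dihydropyran (step 11).

## Route

**Step 1**
Reactants: 1, natural phytol, (2E,7R,11R)-3,7,11,15-tetramethylhexadec-2-en-1-ol
Product: 2, (6R,10R)-6,10,14-trimethylpentadecan-2-one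
Conditions: O3, CH2Cl2/MeOH, −78 °C; then Me2S, −78 °C → rt
Reagents that add atoms: ozone, [O-][O+]=O
Why: Ozonolysis cleaves the only C=C to the methyl ketone; both methyl-bearing stereocentres are remote sp3 carbons and are untouched.

**Step 2**
Reactants: 2
Product: 3, (5R,9R)-5,9,13-trimethyltetradecanoic acid
Conditions: Br2, NaOH, H2O/dioxane, 0 °C → rt; Na2SO3; HCl
Reagents that add atoms: sodium hydroxide, [Na+].[OH-]
Why: Haloform reaction: exhaustive bromination of the methyl group, then hydroxide cleaves the C–CBr3 bond to give the acid one carbon shorter.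

**Step 3**
Reactants: 3
Product: 4, (4R,8R)-1-iodo-4,8,12-trimethyltridecane
Conditions: PhI(OAc)2, I2, cyclohexane, hν (W lamp), reflux
Reagents that add atoms: iodine, II
Why: Suárez (Hunsdiecker-type) radical iododecarboxylation gives the primary iodide; the stereocentres are not involved.

**Step 4**
Reactants: 5, (S)-3-hydroxybutanoic acid; 6, pivalaldehyde
Product: 7, (2S,6S)-2-tert-butyl-6-methyl-1,3-dioxan-4-one (cis)
Conditions: p-TsOH (cat.), CH2Cl2, reflux, Dean–Stark; recrystallise (Et2O/pentane, −78 °C)
Reagents that add atoms: none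
Why: Acetalisation under thermodynamic control gives the cis (diequatorial) dioxanone, so the acetal centre is set by the purchased carbinol centre.

**Step 5**
Reactants: 7
Product: 8, (S)-2-tert-butyl-6-methyl-4H-1,3-dioxin-4-one
Conditions: NBS, AIBN (cat.), CCl4, reflux; then Et3N, 0 °C → rt
Reagents that add atoms: none
Why: Radical bromination at C6 and dehydrobromination give Seebach's dioxinone; the acetal centre survives as the only stereocentre.

**Step 6**
Reactants: 4; 8
Product: 9, (2S,6R)-2-tert-butyl-6-methyl-6-[(4R,8R)-4,8,12-trimethyltridecyl]-1,3-dioxan-4-one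
Conditions: 4 (2.2 equiv), t-BuLi, Et2O/pentane, −78 °C; CuI (1.1 equiv), −40 °C; then 8, THF, −78 → −30 °C; aq NH4Cl
Reagents that add atoms: none
Why: Gilman cuprate conjugate addition to the chiral dioxinone occurs trans to the tert-butyl group (Seebach), so the acetal centre sets the new quaternary carbon as R (future C2).

**Step 7**
Reactants: 9; 10, propyne
Product: 11, (6R,10R,14R)-6-hydroxy-6,10,14,18-tetramethylnonadec-2-yn-4-one
Conditions: propyne, n-BuLi, THF, −78 °C; BF3·OEt2; then 9, −78 °C; aq NH4Cl, rt
Reagents that add atoms: none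
Why: Yamaguchi-type BF3-promoted addition of the lithium acetylide to the lactone carbonyl stops at the ketone, and the hemiacetal released on work-up loses pivalaldehyde to unveil the tertiary alcohol without touching C2.

**Step 8**
Reactants: 12, 3-methylfuran-2(5H)-one
Product: 13, 3-methyl-2-(trimethylsilyloxy)furan
Conditions: Me3SiCl, Et3N, Et2O, 0 °C → rt; filter, distil
Reagents that add atoms: chlorotrimethylsilane, C[Si](C)(C)Cl
Why: O-silylation of the butenolide dienolate gives the aromatic, electron-rich 2-silyloxyfuran diene.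

**Step 9** (key step, forms the benzenoid ring)
Reactants: 11; 13
Product: 14, (3R,7R,11R)-1-(2,5-dihydroxy-3,6-dimethylphenyl)-3-hydroxy-3,7,11,15-tetramethylhexadecan-1-one
Conditions: 13 (2.5 equiv), toluene, 80 °C, sealed tube; then PPTS (cat.), MeOH, rt
Reagents that add atoms: none
Why: Diels–Alder cycloaddition of the silyloxyfuran with the ynone joins furan C5 (largest HOMO coefficient, least hindered) to the methyl-bearing β-carbon; the 7-oxanorbornadiene opens with silyloxy assistance and tautomerises to the hydroquinone, creating no stereocentre and leaving C2 untouched under neutral conditions.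

**Step 10**
Reactants: 14
Product: 15, 2-[(3R,7R,11R)-3-hydroxy-3,7,11,15-tetramethylhexadecyl]-3,6-dimethylcyclohexa-2,5-diene-1,4-dione
Conditions: H2 (4 atm), 10% Pd/C, AcOH/EtOAc, 40 °C; filter; then aq FeCl3, Et2O, rt
Reagents that add atoms: none
Why: Hydrogenolysis of the ortho-hydroxyaryl ketone to CH2 (via the benzylic alcohol), then oxidation of the air-sensitive hydroquinone (not isolated) to the p-quinone; the tertiary carbinol is not involved.

**Step 11**
Reactants: 15
Product: 16, (2R,4′R,8′R)-β-tocopherol
Conditions: SnCl2·2H2O, conc. HCl, MeOH, 65 °C, N2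
Reagents that add atoms: none
Why: Reductive cyclisation: the tertiary hydroxyl adds to the adjacent quinone carbonyl (future C8a) to give the cyclic hemiketal, which is reduced to the chromanol; the C2–O bond is never broken, so R is retained, as known for tocopherolquinone → tocopherol.

## Compound list

1 | natural phytol, (2E,7R,11R)-3,7,11,15-tetramethylhexadec-2-en-1-ol | OC/C=C(\C)CCC[C@H](C)CCC[C@H](C)CCCC(C)C | starting material
2 | (6R,10R)-6,10,14-trimethylpentadecan-2-one | CC(=O)CCC[C@H](C)CCC[C@H](C)CCCC(C)C | intermediate
3 | (5R,9R)-5,9,13-trimethyltetradecanoic acid | OC(=O)CCC[C@H](C)CCC[C@H](C)CCCC(C)C | intermediate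
4 | (4R,8R)-1-iodo-4,8,12-trimethyltridecane | ICCC[C@H](C)CCC[C@H](C)CCCC(C)C | intermediate
5 | (S)-3-hydroxybutanoic acid | C[C@H](O)CC(=O)O | starting material
6 | pivalaldehyde | CC(C)(C)C=O | starting material
7 | (2S,6S)-2-tert-butyl-6-methyl-1,3-dioxan-4-one | C[C@H]1CC(=O)O[C@@H](C(C)(C)C)O1 | intermediate
8 | (S)-2-tert-butyl-6-methyl-4H-1,3-dioxin-4-one | CC1=CC(=O)O[C@@H](C(C)(C)C)O1 | intermediate
9 | (2S,6R)-2-tert-butyl-6-methyl-6-[(4R,8R)-4,8,12-trimethyltridecyl]-1,3-dioxan-4-one | C[C@@]1(CCC[C@H](C)CCC[C@H](C)CCCC(C)C)CC(=O)O[C@@H](C(C)(C)C)O1 | intermediate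
10 | propyne | CC#C | starting material
11 | (6R,10R,14R)-6-hydroxy-6,10,14,18-tetramethylnonadec-2-yn-4-one | CC#CC(=O)C[C@](C)(O)CCC[C@H](C)CCC[C@H](C)CCCC(C)C | intermediate
12 | 3-methylfuran-2(5H)-one | CC1=CCOC1=O | starting material
13 | 3-methyl-2-(trimethylsilyloxy)furan | Cc1ccoc1O[Si](C)(C)C | intermediate
14 | (3R,7R,11R)-1-(2,5-dihydroxy-3,6-dimethylphenyl)-3-hydroxy-3,7,11,15-tetramethylhexadecan-1-one | Cc1cc(O)c(C)c(C(=O)C[C@](C)(O)CCC[C@H](C)CCC[C@H](C)CCCC(C)C)c1O | intermediate
15 | 2-[(3R,7R,11R)-3-hydroxy-3,7,11,15-tetramethylhexadecyl]-3,6-dimethylcyclohexa-2,5-diene-1,4-dione | CC1=CC(=O)C(C)=C(CC[C@](C)(O)CCC[C@H](C)CCC[C@H](C)CCCC(C)C)C1=O | intermediate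
16 | (2R,4′R,8′R)-β-tocopherol | Cc1cc(O)c(C)c2c1O[C@](C)(CCC[C@H](C)CCC[C@H](C)CCCC(C)C)CC2 | target

## Step count

Total steps: 11. Longest linear sequence: 8 (steps 1, 2, 3, 6, 7, 9, 10, 11 from phytol).

## Steps most likely to fail, with fallbacks

1. **Step 9 (Diels–Alder with a β-methyl ynone).** The silyloxyfuran may give only the vinylogous Michael adduct, or the cycloaddition may be too slow. Fallback: use (E)-2-methyl-1-(trimethylsilyloxy)buta-1,3-diene (from tiglic aldehyde) in a normal-demand Diels–Alder with 11 and dehydrogenate with DDQ to the 2-acyl-3,6-dimethylphenol. After carbonyl removal, the second oxygen is introduced by para-oxidation of the phenol (Fremy's salt or salcomine/O2) to reach quinone 15.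

2. **Step 10 (carbonyl removal next to the β-tertiary alcohol).** Retro-aldol or dehydration/oxa-Michael would destroy or scramble C2. Fallback: reverse the order. Oxidise 14 to the acylquinone (Ag2O), close the pyran first by the hemiketal/reduction sequence of step 11 to the (R)-6-hydroxychroman-4-one, then remove the C4 carbonyl by Clemmensen reduction (Zn(Hg), HCl) once the tertiary oxygen is locked as the ring ether.

3. **Step 7 (stopping acetylide addition at the ketone on an acylal-type lactone).** Over-addition or acetal opening by BF3 are the risks. Fallback: a redox route. Reduce 9 with DIBAL (−78 °C) to the β-hydroxy aldehyde (lactol), add 1-propynylmagnesium bromide, and oxidise the propargylic alcohol with MnO2 to 11.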